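**Plan**
- Cuts: in each 2,4-dihydroxyphenyl ring (A, A') the bonds C1–C2 and C5–C6 are cut first. The two C(=O)–C≡ bonds follow, then the two CH–CH2Ar bonds of the C4 core.
- Enabling feature: rings A and A' carry the acyl carbon on C1 and OH on C2 and C4. This pattern results when a 1,1,3-trioxygenated butadiene (C2–C5) adds to a terminal alkynyl ketone (C1, C6) and the adduct loses methanol.
- Forward: dimethyl acetylenedicarboxylate is dibenzylated in one flask to a Z maleate (rings B, B' are bought) and reduced. The diester is turned into the bis(N-methoxy-N-methylamide) and then the bis(ethynyl ketone). Rings A and A' are closed last and together.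
- Stereochemistry: both centres arise in one syn addition of H2 to the Z tetrasubstituted alkene, which gives the meso (R,S) pair. Every later step avoids enolising conditions.
- Protecting groups: the hydrogenation strips the benzyl ethers, so they are put back at once and removed at the end by neutral hydrogenolysis.

Key step: step 8

Remark: the two [C@@H] descriptors of the target correspond to (2S,3R) = (2R,3S), the achiral meso isomer, so only relative configuration has to be controlled.

Step 1
Reactants: 1 4-(benzyloxy)benzyl chloride; 2 dimethyl acetylenedicarboxylate; 3 4-(benzyloxy)benzyl bromide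
Product: 7 dimethyl (Z)-2,3-bis[4-(benzyloxy)benzyl]but-2-enedioate, via benzylic Grignard reagent 4 (not isolated), via benzylic copper reagent 5 (not isolated), via alkenylcopper adduct 6 (not isolated)
Conditions: 1, Mg, THF, 0 °C; CuBr·SMe2, THF, −40 °C; 2, −78 °C; then HMPA, 3, −78 °C → rt; aq. NH4Cl
Reagents that add atoms: none
Why: Tandem vicinal dialkylation of an acetylenedicarboxylate, a known way to 2,3-disubstituted maleates: the Grignard-derived monovalent copper reagent 5 adds syn across the triple bond (carbocupration), and the alkenylcopper 6 is alkylated with retention by the reactive benzylic bromide in the presence of HMPA, which leaves the two esters cis.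

Step 2
Reactants: 7 dimethyl (Z)-2,3-bis[4-(benzyloxy)benzyl]but-2-enedioate
Product: 9 dimethyl (2R,3S)-2,3-bis(4-hydroxybenzyl)butanedioate (meso), via debenzylated maleate 8 (not isolated)
Conditions: H2 (5 bar), 10% Pd/C, EtOAc–MeOH, rt
Reagents that add atoms: none
Why: Heterogeneous catalytic hydrogenation adds both hydrogens to the same face of the Z tetrasubstituted alkene, so the two stereocentres are created together and can only stand in the meso (2R,3S) relation; the aryl benzyl ethers cannot survive these conditions, and their hydrogenolysis is accepted and made good in step 3.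

Step 3
Reactants: 9 dimethyl (2R,3S)-2,3-bis(4-hydroxybenzyl)butanedioate
Product: 10 dimethyl (2R,3S)-2,3-bis[4-(benzyloxy)benzyl]butanedioate (meso)
Conditions: BnBr, K2CO3, acetone, reflux
Reagents that add atoms: benzyl bromide, BrCc1ccccc1
Why: Williamson ether synthesis on the two phenols; K2CO3 deprotonates phenols but is far too weak to enolise the esters, so the meso centres are untouched.

Step 4
Reactants: 10 dimethyl (2R,3S)-2,3-bis[4-(benzyloxy)benzyl]butanedioate
Product: 11 (2R,3S)-2,3-bis[4-(benzyloxy)benzyl]-N1,N4-dimethoxy-N1,N4-dimethylbutanediamide (meso)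
Conditions: MeNHOMe·HCl, AlMe3, CH2Cl2, 0 °C → reflux; then 1 M HCl, 0 °C
Reagents that add atoms: N,O-dimethylhydroxylamine hydrochloride, CNOC.Cl
Why: Aluminium-amide aminolysis of esters (Weinreb amide formation) works on α-branched esters under weakly basic conditions, so both esters should be exchanged without epimerisation, and the tertiary amides cannot close to an imide.

Step 5
Reactants: 11 meso bis(N-methoxy-N-methylamide); 12 ethynylmagnesium bromide
Product: 14 (4R,5S)-4,5-bis[4-(benzyloxy)benzyl]octa-1,7-diyne-3,6-dione (meso), via twofold tetrahedral magnesium adduct 13 (not isolated)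
Conditions: 12 (6 equiv), THF, 0 °C → rt; inverse quench into cold 1 M HCl/Et2O
Reagents that add atoms: none
Why: Weinreb ketone synthesis: each amide takes up one acetylide to give the chelated adduct 13, which resists a second addition and enolisation until the inverse quench into cold acid, where the liberated amine is protonated at once and cannot add to the new ynones.

Step 6
Reactants: 15 methyl acetoacetate
Product: 16 methyl 3-(trimethylsilyloxy)but-2-enoate (E/Z mixture, geometry of no consequence)
Conditions: TMSCl, Et3N, hexane, rt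
Reagents that add atoms: chlorotrimethylsilane, C[Si](C)(C)Cl
Why: O-silylation of the enol form of a β-keto ester with TMSCl and Et3N is the standard first stage in the preparation of 1,3-bis(silyloxy)dienes.

Step 7
Reactants: 16 methyl 3-(trimethylsilyloxy)but-2-enoate
Product: 18 1-methoxy-1,3-bis(trimethylsilyloxy)buta-1,3-diene, via lithium dienolate 17 (not isolated)
Conditions: LiN(iPr)2, THF, −78 °C; TMSCl, −78 °C → rt; distillation
Reagents that add atoms: chlorotrimethylsilane, C[Si](C)(C)Cl
Why: Kinetic γ-deprotonation of the vinylogous ester gives the extended enolate 17, which is silylated on oxygen (silyl ketene acetal formation); the geometry at the ketene acetal is erased later.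

Step 8
Reactants: 14 (4R,5S)-4,5-bis[4-(benzyloxy)benzyl]octa-1,7-diyne-3,6-dione; 18 1-methoxy-1,3-bis(trimethylsilyloxy)buta-1,3-diene (two molecules are incorporated)
Product: 21 (2R,3S)-2,3-bis[4-(benzyloxy)benzyl]-1,4-bis(2,4-dihydroxyphenyl)butane-1,4-dione (meso), via twofold cyclohexadiene cycloadduct 19 (not isolated), via tetrakis(trimethylsilyl) ether 20 (not isolated)
Conditions: 18 (5 equiv), toluene, rt → 60 °C; then 0.5 M aq. citric acid, THF, rt
Reagents that add atoms: none
Why: Each terminal ynone of 14 is a strongly polarised dienophile and 18 a strongly polarised diene, so a thermal, concerted but asynchronous [4+2] cycloaddition joins the unsubstituted diene terminus (C4 of 18) to the alkyne CH and the ketene acetal carbon (C1 of 18) to the acyl-bearing alkyne carbon, giving the bis(cyclohexa-1,4-diene) 19. The closest known reaction type is the Diels–Alder benzannulation of alkynyl ketones and esters with 1,3-dioxygenated silyloxydienes to give resorcinols. Rings A and A' are each closed by this intermolecular six-membered cycloaddition, which forms the C1–C2 and C5–C6 bonds of the arene; loss of methanol from the mixed ketal carbon and the ring CH2 aromatises 19 to 20, and the mild acid work-up removes the four trimethylsilyl groups. No lasting stereocentre is created, since the ketal carbons of 19 are stereogenic only until aromatisation and the two existing centres are spectators. The selectivity needed is regiochemical (2,4- and not 3,5-dihydroxy), and it is secured by the two donor oxygens, which make C4 of the diene its nucleophilic end, matched with the carbonyl group, which makes the alkyne CH the electrophilic end; a stepwise Michael–cyclisation path would close the same ring. As neither base nor strong acid is present, the enolisable meso centres should keep their configuration, furan formation from the 1,4-diketone should not start, and the benzyl ethers are inert.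

Step 9
Reactants: 21 (2R,3S)-2,3-bis[4-(benzyloxy)benzyl]-1,4-bis(2,4-dihydroxyphenyl)butane-1,4-dione
Product: 22 (2R,3S)-1,4-bis(2,4-dihydroxyphenyl)-2,3-bis(4-hydroxybenzyl)butane-1,4-dione (meso, CNP0406969.1)
Conditions: H2 (1 atm), 10% Pd/C, EtOAc–EtOH, rt
Reagents that add atoms: none
Why: Catalytic hydrogenolysis of aryl benzyl ethers under neutral conditions; the 2,4-dihydroxyphenyl ketones are hydrogen-bonded vinylogous acids that should not be reduced at 1 atm, and the absence of acid and base protects the meso centres and prevents furan formation.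

**Compound list**
1 | 4-(benzyloxy)benzyl chloride | ClCc1ccc(OCc2ccccc2)cc1 | starting material
2 | dimethyl acetylenedicarboxylate | COC(=O)C#CC(=O)OC | starting material
3 | 4-(benzyloxy)benzyl bromide | BrCc1ccc(OCc2ccccc2)cc1 | starting material
4 | 4-(benzyloxy)benzylmagnesium chloride | Cl[Mg]Cc1ccc(OCc2ccccc2)cc1 | intermediate
5 | 4-(benzyloxy)benzylcopper (SMe2 ligand omitted) | [Cu]Cc1ccc(OCc2ccccc2)cc1 | intermediate
6 | dimethyl 2-[4-(benzyloxy)benzyl]-3-cupriobut-2-enedioate, ester groups cis | COC(=O)/C(Cc1ccc(OCc2ccccc2)cc1)=C(/[Cu])C(=O)OC | intermediate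
7 | dimethyl (Z)-2,3-bis[4-(benzyloxy)benzyl]but-2-enedioate | COC(=O)/C(Cc1ccc(OCc2ccccc2)cc1)=C(/Cc1ccc(OCc2ccccc2)cc1)C(=O)OC | intermediate
8 | dimethyl (Z)-2,3-bis(4-hydroxybenzyl)but-2-enedioate | COC(=O)/C(Cc1ccc(O)cc1)=C(/Cc1ccc(O)cc1)C(=O)OC | intermediate
9 | dimethyl (2R,3S)-2,3-bis(4-hydroxybenzyl)butanedioate (meso) | COC(=O)[C@@H](Cc1ccc(O)cc1)[C@@H](Cc1ccc(O)cc1)C(=O)OC | intermediate
10 | dimethyl (2R,3S)-2,3-bis[4-(benzyloxy)benzyl]butanedioate (meso) | COC(=O)[C@@H](Cc1ccc(OCc2ccccc2)cc1)[C@@H](Cc1ccc(OCc2ccccc2)cc1)C(=O)OC | intermediate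
11 | (2R,3S)-2,3-bis[4-(benzyloxy)benzyl]-N1,N4-dimethoxy-N1,N4-dimethylbutanediamide (meso) | CON(C)C(=O)[C@@H](Cc1ccc(OCc2ccccc2)cc1)[C@@H](Cc1ccc(OCc2ccccc2)cc1)C(=O)N(C)OC | intermediate
12 | ethynylmagnesium bromide | C#C[Mg]Br | starting material
13 | twofold tetrahedral adduct, bis(bromomagnesium alkoxide), hemiaminal carbons unassigned | C#CC(O[Mg]Br)(N(C)OC)[C@@H](Cc1ccc(OCc2ccccc2)cc1)[C@@H](Cc1ccc(OCc2ccccc2)cc1)C(O[Mg]Br)(N(C)OC)C#C | intermediate
14 | (4R,5S)-4,5-bis[4-(benzyloxy)benzyl]octa-1,7-diyne-3,6-dione (meso) | C#CC(=O)[C@@H](Cc1ccc(OCc2ccccc2)cc1)[C@@H](Cc1ccc(OCc2ccccc2)cc1)C(=O)C#C | intermediate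
15 | methyl acetoacetate | CC(=O)CC(=O)OC | starting material
16 | methyl 3-(trimethylsilyloxy)but-2-enoate (E/Z mixture) | COC(=O)C=C(C)O[Si](C)(C)C | intermediate
17 | lithium 1-methoxy-3-(trimethylsilyloxy)buta-1,3-dien-1-olate | [Li]OC(OC)=CC(=C)O[Si](C)(C)C | intermediate
18 | 1-methoxy-1,3-bis(trimethylsilyloxy)buta-1,3-diene | C=C(O[Si](C)(C)C)/C=C(/OC)O[Si](C)(C)C | intermediate
19 | (2R,3S)-2,3-bis[4-(benzyloxy)benzyl]-1,4-bis[6-methoxy-4,6-bis(trimethylsilyloxy)cyclohexa-1,4-dien-1-yl]butane-1,4-dione, ketal carbons unassigned | O=C(C1=CCC(O[Si](C)(C)C)=CC1(OC)O[Si](C)(C)C)[C@@H](Cc1ccc(OCc2ccccc2)cc1)[C@@H](Cc1ccc(OCc2ccccc2)cc1)C(=O)C1=CCC(O[Si](C)(C)C)=CC1(OC)O[Si](C)(C)C | intermediate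
20 | (2R,3S)-2,3-bis[4-(benzyloxy)benzyl]-1,4-bis[2,4-bis(trimethylsilyloxy)phenyl]butane-1,4-dione | O=C(c1ccc(O[Si](C)(C)C)cc1O[Si](C)(C)C)[C@@H](Cc1ccc(OCc2ccccc2)cc1)[C@@H](Cc1ccc(OCc2ccccc2)cc1)C(=O)c1ccc(O[Si](C)(C)C)cc1O[Si](C)(C)C | intermediate
21 | (2R,3S)-2,3-bis[4-(benzyloxy)benzyl]-1,4-bis(2,4-dihydroxyphenyl)butane-1,4-dione (meso) | O=C(c1ccc(O)cc1O)[C@@H](Cc1ccc(OCc2ccccc2)cc1)[C@@H](Cc1ccc(OCc2ccccc2)cc1)C(=O)c1ccc(O)cc1O | intermediate
22 | (2R,3S)-1,4-bis(2,4-dihydroxyphenyl)-2,3-bis(4-hydroxybenzyl)butane-1,4-dione (meso) | O=C(c1ccc(O)cc1O)[C@@H](Cc1ccc(O)cc1)[C@@H](Cc1ccc(O)cc1)C(=O)c1ccc(O)cc1O | target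

Total step count: 9. Longest linear sequence: 7 (steps 1, 2, 3, 4, 5, 8, 9).

**Steps most likely to fail**

Step 1. Three processes threaten this step:
- homocoupling while the benzylic Grignard reagent forms
- slow capture of the alkenylcopper by the benzylic bromide, so that protonation on work-up takes over
- Z-to-E leakage through the copper allenolate while the mixture warms

The fallback sets out from 1 and comes back at 7. Commercial 2,3-dibromomaleic anhydride is esterified (MeOH, cat. H2SO4, reflux) to dimethyl (Z)-2,3-dibromobut-2-enedioate F1, whose cis ester relation is inherited from the ring. Compound 1 is converted with Zn dust and LiCl in THF into 4-(benzyloxy)benzylzinc chloride F2. A twofold Negishi coupling of F1 with F2 (Pd(PPh3)4, THF, rt → 50 °C) should replace both bromides with retention and give 7. The two C–C bonds are then made on an alkene of fixed geometry, not across an alkyne.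

Step 2. The double bond may migrate into a benzylic position on the palladium surface before the second hydrogen arrives. That would uncouple the two hydrogen deliveries and erode the meso selectivity. Reduction of the tetrasubstituted alkene may also be slow. The fallback sets out from 7 and comes back at 9, and it uses a ring as the stereochemical template.
- Saponification (LiOH, THF–H2O) and acidification should give the dialkylmaleic acid, which closes by itself to 3,4-bis[4-(benzyloxy)benzyl]furan-2,5-dione F3. Any E diacid cannot close and is washed out with base.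
- Hydrogenation of F3 (H2, Pd/C, EtOAc) takes place on a flat five-membered ring. Even after migration to an exocyclic benzylidene position, hydrogen is delivered to the face opposite the resident benzyl group. Both paths therefore end in cis-(3R,4S)-3,4-bis(4-hydroxybenzyl)oxolane-2,5-dione F4.
- Fischer esterification of F4 (MeOH, cat. H2SO4, reflux) opens the anhydride and gives 9.

Step 8. Three processes threaten this step:
- incomplete reaction at the second ynone
- oligomerisation of the sensitive diynedione on heating
- expulsion of silanol in place of methanol from the mixed ketal, which would leave the C2 oxygen methylated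

The fallback sets out from 14 and comes back at 20. Dimedone is bis-silylated (TMSOTf, Et3N, Et2O, 0 °C) to 5,5-dimethyl-1,3-bis(trimethylsilyloxy)cyclohexa-1,3-diene F5. Heating 14 with F5 (toluene, sealed tube, 140 °C) should give, by the same polarity-matched [4+2] addition, the twofold bicyclo[2.2.2]octadiene adduct F6. This adduct aromatises by retro-Diels–Alder loss of the gem-dimethyl bridge and so gives 20 without any ketal and without a choice of leaving group. The citric acid work-up of step 8 then leads to 21.

**Further compounds**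
F1 | step 1 | dimethyl (Z)-2,3-dibromobut-2-enedioate | COC(=O)/C(Br)=C(/Br)C(=O)OC
F2 | step 1 | 4-(benzyloxy)benzylzinc chloride | Cl[Zn]Cc1ccc(OCc2ccccc2)cc1
F3 | step 2 | 3,4-bis[4-(benzyloxy)benzyl]furan-2,5-dione | O=C1OC(=O)C(Cc2ccc(OCc3ccccc3)cc2)=C1Cc1ccc(OCc2ccccc2)cc1
F4 | step 2 | cis-(3R,4S)-3,4-bis(4-hydroxybenzyl)oxolane-2,5-dione | O=C1OC(=O)[C@@H](Cc2ccc(O)cc2)[C@H]1Cc1ccc(O)cc1
F5 | step 8 | 5,5-dimethyl-1,3-bis(trimethylsilyloxy)cyclohexa-1,3-diene | CC1(C)CC(O[Si](C)(C)C)=CC(O[Si](C)(C)C)=C1
F6 | step 8 | twofold bicyclo[2.2.2]octa-2,5-diene adduct of 14 and F5, bridgeheads unassigned | O=C(C1=CC2C(O[Si](C)(C)C)=CC1(O[Si](C)(C)C)CC2(C)C)[C@@H](Cc1ccc(OCc2ccccc2)cc1)[C@@H](Cc1ccc(OCc2ccccc2)cc1)C(=O)C1=CC2C(O[Si](C)(C)C)=CC1(O[Si](C)(C)C)CC2(C)C
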